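**Retrosynthetic overview**
1. The chalcone C=C is disconnected by Claisen–Schmidt logic between the C8 acetyl group of a (3S)-chromanol and 4-(methoxymethoxy)benzaldehyde; both MOM ethers are removed last.
2. The strategy rests on C3, the only stereocentre: a carbinol carbon of dihydropyran ring B, lying between quaternary C2 (bearing O1 and two methyls) and the benzylic C4 methylene on C4a of ring A. Its ketone has two α-carbons of comparable bulk, so the C3–H bond is made by a ketoreductase, whose pocket rather than a size difference picks the face.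
3. The C3 ketone comes from the C3=C4 chromene by epoxidation and Meinwald rearrangement (hydride shift from C3 to C4).
4. Ring order: ring A is bought (phloroacetophenone); ring B is closed by prenal annulation after the para hydroxyl is capped as a MOM ether, which forces O1 to come from an ortho hydroxyl and places the acetyl on C8; ring C arrives with the aldehyde.

Key step: step 5

Remark: the C5 phenol is carried as its methoxymethyl ether from step 1 to the last step, so the enzymatic step runs on the 5-O-MOM ketone 7 and gives the 5-O-MOM alcohol 8. This spares a deprotection and reprotection around the key step and keeps the electron-rich ketone less prone to aerial oxidation.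

**Route**

Step 1
Reactants: 1 2,4,6-trihydroxyacetophenone
Product: 2 1-[2,6-dihydroxy-4-(methoxymethoxy)phenyl]ethanone
Conditions: MOMCl (1.0 equiv), K2CO3, acetone, 0 °C to rt
Reagents that add atoms: chloromethyl methyl ether (MOMCl), COCCl
Why: Phenol O-alkylation (MOM ether formation) in which the 4-OH, the most acidic hydroxyl and the only one not tied to the acetyl carbonyl, should react first with one equivalent of MOMCl, any bis-ether being removed by chromatography.

Step 2
Reactants: 2 1-[2,6-dihydroxy-4-(methoxymethoxy)phenyl]ethanone; 3 3-methylbut-2-enal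
Product: 5 1-[7-hydroxy-5-(methoxymethoxy)-2,2-dimethyl-2H-chromen-8-yl]ethanone, via ortho-quinone methide 4 (not isolated)
Conditions: 3 (1.2 equiv), ethylenediammonium diacetate (10 mol%), toluene, 110 °C
Reagents that add atoms: none
Why: Chromene annulation (Knoevenagel-type condensation at the ring carbon next to a free OH, dehydration to the ortho-quinone methide, oxa-6π electrocyclisation), in which the blocked O4 forces the pyran oxygen to come from a hydroxyl ortho to the acetyl and the equivalence of the two free ring positions gives a single regioisomer with the acetyl on C8.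

Step 3
Reactants: 5 1-[7-hydroxy-5-(methoxymethoxy)-2,2-dimethyl-2H-chromen-8-yl]ethanone
Product: 6 1-[3,4-epoxy-7-hydroxy-5-(methoxymethoxy)-2,2-dimethylchroman-8-yl]ethanone (racemic, cis-fused epoxide, used crude after cold evaporation)
Conditions: dimethyldioxirane (1.1 equiv, acetone solution), CH2Cl2, −20 °C
Reagents that add atoms: dimethyldioxirane, CC1(C)OO1
Why: Dioxirane epoxidation of the electron-rich C3=C4 alkene, which should react far faster than the hydrogen-bonded acylphenol ring, under acid-free conditions that keep the labile benzylic epoxide intact; the two new stereocentres form as a racemate and both are erased in step 4.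

Step 4
Reactants: 6 1-[3,4-epoxy-7-hydroxy-5-(methoxymethoxy)-2,2-dimethylchroman-8-yl]ethanone
Product: 7 8-acetyl-7-hydroxy-5-(methoxymethoxy)-2,2-dimethylchroman-3-one
Conditions: ZnI2 (10 mol%), CH2Cl2, 0 °C to rt
Reagents that add atoms: none
Why: Meinwald rearrangement, in which zinc coordination opens the C4–O bond to a benzylic cation stabilised by O1, O5 and O7 and a 1,2-hydride shift from C3 to C4 leaves the carbonyl at C3.

Step 5
Reactants: 7 8-acetyl-7-hydroxy-5-(methoxymethoxy)-2,2-dimethylchroman-3-one
Product: 8 1-[(3S)-3,7-dihydroxy-5-(methoxymethoxy)-2,2-dimethylchroman-8-yl]ethanone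
Conditions: (S)-selective ketoreductase (hit from an NADPH-dependent panel), NADP+ (cat.), i-PrOH (15% v/v), DMSO (5% v/v), potassium phosphate buffer pH 7.0, MgSO4 (2 mM), 30 °C, N2
Reagents that add atoms: none
Why: In the active site the C3 carbonyl is held by the catalytic tyrosine and serine while NADPH passes its C4 hydride to the Re face of C3 (priorities O > C2 > C4) and the tyrosine protonates the oxygen; oxidation of isopropanol by the same enzyme regenerates NADPH. The closest known reaction type is the ketoreductase (alcohol dehydrogenase) reduction of 2-tetralones and related cyclic benzyl alkyl ketones with cofactor recycling. No ring is closed and no skeletal bond is formed; only the C3–H bond is made. The C3 stereocentre is set by the enzyme pocket alone (catalyst control on an achiral substrate), and since panels hold enzymes of both facial preferences the (S)-selective one is found by screening. The step needs face selectivity between two flanks of similar bulk (C2 with its methyls and O1 against the C4 methylene on ring A), which the shaped pocket supplies, and chemoselectivity for the ring ketone over the C8 acetyl, which is secured because that acetyl is conjugated, flanked at both ortho positions and locked in a hydrogen bond to the 7-OH. Neutral pH and fast turnover should outrun enolisation toward C4 and aerial oxidation of the ketone.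

Step 6
Reactants: 9 4-hydroxybenzaldehyde
Product: 10 4-(methoxymethoxy)benzaldehyde
Conditions: MOMCl (1.2 equiv), K2CO3, acetone, rt
Reagents that add atoms: chloromethyl methyl ether (MOMCl), COCCl
Why: Phenol O-alkylation (MOM ether formation) masks the para hydroxyl, whose phenoxide would otherwise deactivate the aldehyde in the aldol step.

Step 7
Reactants: 8 1-[(3S)-3,7-dihydroxy-5-(methoxymethoxy)-2,2-dimethylchroman-8-yl]ethanone; 10 4-(methoxymethoxy)benzaldehyde
Product: 12 (E)-1-[(3S)-3,7-dihydroxy-5-(methoxymethoxy)-2,2-dimethylchroman-8-yl]-3-[4-(methoxymethoxy)phenyl]prop-2-en-1-one, via aldol adduct 11 (not isolated)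
Conditions: 10 (1.3 equiv), KOH (50% aq., excess), EtOH, 0 °C to rt, Ar, dark
Reagents that add atoms: none
Why: Claisen–Schmidt condensation (crossed aldol of the methyl ketone enolate with the non-enolisable aldehyde, then E1cB dehydration) should give the thermodynamically favoured E-enone, while C3, a carbinol carbon with no acidic hydrogen, is untouched.

Step 8
Reactants: 12 (E)-1-[(3S)-3,7-dihydroxy-5-(methoxymethoxy)-2,2-dimethylchroman-8-yl]-3-[4-(methoxymethoxy)phenyl]prop-2-en-1-one
Product: 13 (E)-3-(4-hydroxyphenyl)-1-[(3S)-3,5,7-trihydroxy-2,2-dimethylchroman-8-yl]prop-2-en-1-one (target)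
Conditions: 3 M aq. HCl, MeOH, rt, Ar, dark
Reagents that add atoms: none
Why: Acid-catalysed acetal cleavage of both aryl MOM ethers at room temperature, mild enough that oxa-Michael closure of the 7-OH onto the enone should stay slow, and without effect on the C3 carbinol.

**Compound list**
1 | 2,4,6-trihydroxyacetophenone | CC(=O)c1c(O)cc(O)cc1O | starting material
2 | 1-[2,6-dihydroxy-4-(methoxymethoxy)phenyl]ethanone | CC(=O)c1c(O)cc(OCOC)cc1O | intermediate
3 | 3-methylbut-2-enal | CC(C)=CC=O | starting material
4 | 2-acetyl-3-hydroxy-5-(methoxymethoxy)-6-(3-methylbut-2-en-1-ylidene)cyclohexa-2,4-dien-1-one (ortho-quinone methide, not isolated) | CC(=O)C1=C(O)C=C(OCOC)C(=CC=C(C)C)C1=O | intermediate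
5 | 1-[7-hydroxy-5-(methoxymethoxy)-2,2-dimethyl-2H-chromen-8-yl]ethanone | CC(=O)c1c(O)cc(OCOC)c2C=CC(C)(C)Oc12 | intermediate
6 | 1-[3,4-epoxy-7-hydroxy-5-(methoxymethoxy)-2,2-dimethylchroman-8-yl]ethanone (racemic, cis-fused) | CC(=O)c1c(O)cc(OCOC)c2C3OC3C(C)(C)Oc12 | intermediate
7 | 8-acetyl-7-hydroxy-5-(methoxymethoxy)-2,2-dimethylchroman-3-one | CC(=O)c1c(O)cc(OCOC)c2CC(=O)C(C)(C)Oc12 | intermediate
8 | 1-[(3S)-3,7-dihydroxy-5-(methoxymethoxy)-2,2-dimethylchroman-8-yl]ethanone | CC(=O)c1c(O)cc(OCOC)c2C[C@H](O)C(C)(C)Oc12 | intermediate
9 | 4-hydroxybenzaldehyde | O=Cc1ccc(O)cc1 | starting material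
10 | 4-(methoxymethoxy)benzaldehyde | COCOc1ccc(C=O)cc1 | intermediate
11 | 1-[(3S)-3,7-dihydroxy-5-(methoxymethoxy)-2,2-dimethylchroman-8-yl]-3-hydroxy-3-[4-(methoxymethoxy)phenyl]propan-1-one (aldol adduct, both epimers at the new carbinol, not isolated) | CC1(C)Oc2c(c(OCOC)cc(O)c2C(=O)CC(O)c2ccc(OCOC)cc2)C[C@@H]1O | intermediate
12 | (E)-1-[(3S)-3,7-dihydroxy-5-(methoxymethoxy)-2,2-dimethylchroman-8-yl]-3-[4-(methoxymethoxy)phenyl]prop-2-en-1-one | CC1(C)Oc2c(c(OCOC)cc(O)c2C(=O)/C=C/c2ccc(OCOC)cc2)C[C@@H]1O | intermediate
13 | (E)-3-(4-hydroxyphenyl)-1-[(3S)-3,5,7-trihydroxy-2,2-dimethylchroman-8-yl]prop-2-en-1-one | CC1(C)Oc2c(c(O)cc(O)c2C(=O)/C=C/c2ccc(O)cc2)C[C@@H]1O | target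

**Step count**
Total: 8 steps. Longest linear sequence: 7 steps (steps 1, 2, 3, 4, 5, 7, 8); step 6 is a one-step side branch.

**Steps most likely to fail, with fallbacks**

Step 5. The panel may contain no enzyme that accepts a ketone with a fully substituted α-carbon, the facial selectivity of the best hit may be insufficient, or enolisation and aerial oxidation in buffer may outpace reduction. The fallback sets C3 by asymmetric epoxidation instead and sets out from chromene 5. Jacobsen–Katsuki epoxidation with the (S,S)-enantiomer of (salen)MnCl (salen = N,N'-bis(3,5-di-tert-butylsalicylidene)-1,2-cyclohexanediamine dianion; 5 mol%), mCPBA and N-methylmorpholine N-oxide in CH2Cl2 at −78 °C should give 1-[(3S,4S)-3,4-epoxy-7-hydroxy-5-(methoxymethoxy)-2,2-dimethylchroman-8-yl]ethanone F1. The sense of induction is taken from that expected for 2,2-dimethylchromenes with this catalyst enantiomer. Hydrogenolysis of the benzylic C4–O bond (H2, Pd/C, EtOAc, rt) leaves the C3–O bond and its configuration untouched and should deliver alcohol 8, where the route is rejoined (steps 3 to 5 are bypassed).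

Step 4. The cationic opening may take other courses: migration of C2 instead of hydride (ring contraction to a dihydrobenzofuran carbaldehyde), capture of the C4 cation by iodide or adventitious water, or Lewis-acid loss of the MOM group. The fallback avoids the cation and sets out from epoxide 6. Hydrogenolysis of the benzylic C4–O bond (H2, Pd/C, EtOAc, rt) should give racemic 1-[3,7-dihydroxy-5-(methoxymethoxy)-2,2-dimethylchroman-8-yl]ethanone F2. Dess–Martin oxidation of its secondary alcohol (Dess–Martin periodinane, NaHCO3, CH2Cl2, 0 °C) should then give ketone 7, where the route is rejoined.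

Step 8. Under acid the 7-OH may add to the enone (chalcone to flavanone isomerisation) faster than the second MOM group is lost. The fallback moves the acid step ahead of enone formation and ends with a neutral deprotection; it sets out from alcohol 8.
- MOM cleavage (3 M aq. HCl, MeOH, rt), harmless at this stage, should give 1-[(3S)-3,5,7-trihydroxy-2,2-dimethylchroman-8-yl]ethanone F3.
- Allylation of the non-chelated 5-OH (allyl bromide, 1.05 equiv, K2CO3, acetone, rt) should give 1-[(3S)-5-(allyloxy)-3,7-dihydroxy-2,2-dimethylchroman-8-yl]ethanone F4.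
- Claisen–Schmidt condensation with commercial 4-(allyloxy)benzaldehyde (KOH, EtOH, rt) should give (E)-1-[(3S)-5-(allyloxy)-3,7-dihydroxy-2,2-dimethylchroman-8-yl]-3-[4-(allyloxy)phenyl]prop-2-en-1-one F5.
- Allyl transfer to morpholine with the zerovalent palladium complex Pd(PPh3)4 (5 mol%, THF, rt) should release target 13 without acid or strong base.

**Further compounds**
F1 | step 5 | 1-[(3S,4S)-3,4-epoxy-7-hydroxy-5-(methoxymethoxy)-2,2-dimethylchroman-8-yl]ethanone | CC(=O)c1c(O)cc(OCOC)c2[C@@H]3O[C@@H]3C(C)(C)Oc12
F2 | step 4 | racemic 1-[3,7-dihydroxy-5-(methoxymethoxy)-2,2-dimethylchroman-8-yl]ethanone | CC(=O)c1c(O)cc(OCOC)c2CC(O)C(C)(C)Oc12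
F3 | step 8 | 1-[(3S)-3,5,7-trihydroxy-2,2-dimethylchroman-8-yl]ethanone | CC(=O)c1c(O)cc(O)c2C[C@H](O)C(C)(C)Oc12
F4 | step 8 | 1-[(3S)-5-(allyloxy)-3,7-dihydroxy-2,2-dimethylchroman-8-yl]ethanone | CC(=O)c1c(O)cc(OCC=C)c2C[C@H](O)C(C)(C)Oc12
F5 | step 8 | (E)-1-[(3S)-5-(allyloxy)-3,7-dihydroxy-2,2-dimethylchroman-8-yl]-3-[4-(allyloxy)phenyl]prop-2-en-1-one | CC1(C)Oc2c(c(OCC=C)cc(O)c2C(=O)/C=C/c2ccc(OCC=C)cc2)C[C@@H]1O
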